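**Plan**
1. Retrosynthesis: after removal of nineteen benzyl ethers and one C8 bromine, the two interflavan bonds are cut, C4(top)–C8(middle) and C4(middle)–C8(bottom).
2. Enabling feature: top and middle units are the same epicatechin 3-O-gallate. In each, C4 of ring C is benzylic to the 5,7-dioxygenated ring A, lies next to the 3-O-galloyl group and is bonded to C8 of ring A of the next unit, so one kind of C4 arylthio donor serves twice.
3. Forward: no ring is formed. The chain is joined top → middle → bottom in one pot: anodic oxidation of the 8-bromo top donor to a C4 cation pool, capture by C8 of the middle donor, a second electrolysis, capture by C8 of penta-O-benzylcatechin.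
4. Stereochemistry: C2 and C3 of all three units come from (−)-epicatechin and (+)-catechin; both new C4 centres are set trans to O3 by the bridging galloyl group.
5. Sulfur is carried as a 2,6-dimethylphenylthio group (hindered sulfur, no thio transfer). C8 is brominated before sulfur is introduced, because N-bromosuccinimide attacks sulfides.
6. One hydrogenolysis then frees all phenols and removes the bromine.

Key step: step 9

Remark: flavan numbering is used (ring A = C4a–C8a, ring B = 2-aryl group, ring C = pyran ring); α is the face of ring C that carries the 2-aryl group of a (2R)-flavan, β the opposite face.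

**Step 1**
Reactants: 1 (−)-epicatechin
Product: 2 5,7,3',4'-tetra-O-benzyl-(−)-epicatechin
Conditions: BnBr (4.4 equiv), K2CO3, DMF, 0 °C to rt
Reagents that add atoms: benzyl bromide, BrCc1ccccc1
Why: Williamson etherification under carbonate conditions alkylates only the four phenols, leaving the secondary 3-OH free and C2/C3 untouched.

**Step 2**
Reactants: 2 5,7,3',4'-tetra-O-benzyl-(−)-epicatechin
Product: 3 (2R,3R,4S)-5,7,3',4'-tetra-O-benzyl-4β-(2-ethoxyethoxy)epicatechin
Conditions: DDQ (2 equiv), 2-ethoxyethanol (5 equiv), CH2Cl2, rt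
Reagents that add atoms: 2-ethoxyethanol, CCOCCO
Why: DDQ benzylic oxidation abstracts hydride from C4 and the alcohol captures the ring-A-stabilised cation trans to the 3-OH (β face); this centre is ionised again later, so its configuration is not critical.

**Step 3**
Reactants: 3 (2R,3R,4S)-5,7,3',4'-tetra-O-benzyl-4β-(2-ethoxyethoxy)epicatechin; 4 3,4,5-tris(benzyloxy)benzoic acid
Product: 5 (2R,3R,4S)-5,7,3',4'-tetra-O-benzyl-4β-(2-ethoxyethoxy)epicatechin 3-O-(3,4,5-tri-O-benzylgallate)
Conditions: DCC, DMAP (cat.), CH2Cl2, rt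
Reagents that add atoms: none
Why: Steglich esterification acylates the secondary 3-OH through the acylpyridinium under neutral conditions that the acid-labile C4 ether tolerates.

**Step 4**
Reactants: 5 (2R,3R,4S)-5,7,3',4'-tetra-O-benzyl-4β-(2-ethoxyethoxy)epicatechin 3-O-(3,4,5-tri-O-benzylgallate); 6 2,6-dimethylbenzenethiol
Product: 7 middle donor, (2R,3S,4S)-5,7,3',4'-tetra-O-benzyl-4β-(2,6-dimethylphenylthio)epicatechin 3-O-(3,4,5-tri-O-benzylgallate)
Conditions: TMSOTf (0.1 equiv), 6 (5 equiv), CH2Cl2, −78 to −40 °C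
Reagents that add atoms: none
Why: Lewis-acid-catalysed SN1 exchange at the acetal-like C4 ionises the C4–O bond to the galloyl-bridged cation, which the excess thiol captures on the β face (3,4-trans) faster than any C8 self-alkylation; an α epimer would serve equally, since both give the same cation in step 9.

**Step 5**
Reactants: 5 (2R,3R,4S)-5,7,3',4'-tetra-O-benzyl-4β-(2-ethoxyethoxy)epicatechin 3-O-(3,4,5-tri-O-benzylgallate)
Product: 8 (2R,3R,4S)-8-bromo-5,7,3',4'-tetra-O-benzyl-4β-(2-ethoxyethoxy)epicatechin 3-O-(3,4,5-tri-O-benzylgallate)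
Conditions: NBS (1.0 equiv), CH2Cl2, dark, −40 to 0 °C
Reagents that add atoms: N-bromosuccinimide, O=C1CCC(=O)N1Br
Why: electrophilic aromatic bromination goes to C8, the most nucleophilic and least hindered position of ring A (C6 lies between two benzyloxy groups), and is placed before sulfur introduction because NBS would activate a sulfide.

**Step 6**
Reactants: 8 (2R,3R,4S)-8-bromo-5,7,3',4'-tetra-O-benzyl-4β-(2-ethoxyethoxy)epicatechin 3-O-(3,4,5-tri-O-benzylgallate); 6 2,6-dimethylbenzenethiol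
Product: 9 top donor, (2R,3S,4S)-8-bromo-5,7,3',4'-tetra-O-benzyl-4β-(2,6-dimethylphenylthio)epicatechin 3-O-(3,4,5-tri-O-benzylgallate)
Conditions: TMSOTf (0.1 equiv), 6 (5 equiv), CH2Cl2, −78 to −30 °C
Reagents that add atoms: none
Why: the same Lewis-acid-catalysed SN1 thiol exchange as in step 4, with the thiol entering trans to the participating 3-O-galloyl group and the aryl bromide inert to the hard acid.

**Step 7**
Reactants: 10 (+)-catechin
Product: 11 5,7,3',4'-tetra-O-benzyl-(+)-catechin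
Conditions: BnBr (4.4 equiv), K2CO3, DMF, 0 °C to rt
Reagents that add atoms: benzyl bromide, BrCc1ccccc1
Why: Williamson etherification of the four phenols only, with the 2,3-trans stereocentres untouched.

**Step 8**
Reactants: 11 5,7,3',4'-tetra-O-benzyl-(+)-catechin
Product: 12 3,5,7,3',4'-penta-O-benzyl-(+)-catechin
Conditions: NaH, BnBr, Bu4NI (cat.), DMF, 0 °C to rt
Reagents that add atoms: benzyl bromide, BrCc1ccccc1
Why: Williamson etherification of the secondary alkoxide caps the 3-OH so that only C8 of ring A remains as a nucleophilic site for the cation in step 9.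

**Step 9**
Reactants: 9 top donor; 7 middle donor; 12 3,5,7,3',4'-penta-O-benzyl-(+)-catechin
Product: 16 nonadeca-O-benzyl 8-bromo trimer (protected target), via top-unit dioxolanylium triflate 13 (not isolated), via dimeric 4-thioether 14 (not isolated), via dimer dioxolanylium triflate 15 (not isolated)
Conditions: divided cell, carbon-felt anode, Pt cathode, Bu4NOTf (0.1 M)/CH2Cl2, TfOH in the cathode chamber, −78 °C: 9 (1.15 equiv), constant current, 1.05 F/mol; current off, 7 (1.0 equiv), 2,6-di-tert-butyl-4-methylpyridine (DTBMP, 2.5 equiv), −78 to −60 °C; constant current, 1.05 F/mol of 7, −78 °C; current off, 12 (1.5 equiv), −78 to −50 °C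
Reagents that add atoms: none
Why: Proposed new method: one-electron anodic oxidation of the aryl sulfide (or of ring A, the hole reaching the same C4–S bond) should trigger mesolytic C4–S cleavage to the arylthiyl radical (which dimerises) and the C4 cation, stabilised by O1, O5 and O7 of ring A and bridged by the 3-O-galloyl carbonyl as the cis-fused dioxolanylium ion 13, which can be stored at −78 °C with no nucleophile present; the closest known reaction types are the one-pot iterative electrochemical glycosylation, in which thioglycosides are oxidised to glycosyl triflate pools and the next thioglycoside is added with the current off, and the hard-acid activation of C4–O flavan donors in the presence of a C4 arylthio group. With the current off, C8 of ring A of 7 should attack C4 of 13 in a Friedel–Crafts alkylation to give 14, whose own C4–S bond stays intact because no oxidant is present, and re-electrolysis should convert 14 into 15, which C8 of 12 captures. No ring is closed. Each new stereocentre (C4 of the top unit, C4 of the middle unit) is set trans to O3 because the bridging galloyl group occupies the α face, and since the cation is planar at C4 the outcome does not depend on the C4 configuration of the thioether. The step needs C8 rather than C6 attack (C8, next to ring oxygen O1, is the less hindered and more nucleophilic site of a 5,7-dibenzyloxyflavan), no S-alkylation or thio transfer (the two ortho methyl groups shield sulfur) and a fixed order of units, secured by the C8 bromine of 9 (the pool cannot condense with itself), a slight excess of 13 over 7 and addition of each nucleophile only after the current is off.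

**Step 10**
Reactants: 16 nonadeca-O-benzyl 8-bromo trimer (protected target)
Product: 17 epicatechin 3-O-gallate-(4β→8)-epicatechin 3-O-gallate-(4β→8)-catechin (target)
Conditions: H2 (1 atm), Pd(OH)2/C, Et3N (2 equiv), THF/MeOH/H2O, rt; filtration under argon, lyophilisation
Reagents that add atoms: none
Why: heterogeneous palladium-catalysed hydrogenolysis should cleave all nineteen O-benzyl bonds and the aryl C8–Br bond (hydrodehalogenation, HBr taken up by Et3N) while leaving the gallate esters, the interflavan bonds and every stereocentre untouched.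

**Compound list**
1 | (−)-epicatechin, (2R,3R) | C1c2c(O)cc(O)cc2O[C@H](c2ccc(O)c(O)c2)[C@@H]1O | starting material
2 | 5,7,3',4'-tetra-O-benzyl-(−)-epicatechin, (2R,3R) | C1c2c(OCc3ccccc3)cc(OCc3ccccc3)cc2O[C@H](c2ccc(OCc3ccccc3)c(OCc3ccccc3)c2)[C@@H]1O | intermediate
3 | (2R,3R,4S)-5,7,3',4'-tetra-O-benzyl-4β-(2-ethoxyethoxy)epicatechin (3,4-trans, free 3-OH) | CCOCCO[C@H]1c2c(OCc3ccccc3)cc(OCc3ccccc3)cc2O[C@H](c2ccc(OCc3ccccc3)c(OCc3ccccc3)c2)[C@@H]1O | intermediate
4 | 3,4,5-tris(benzyloxy)benzoic acid | OC(=O)c1cc(OCc2ccccc2)c(OCc2ccccc2)c(OCc2ccccc2)c1 | starting material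
5 | (2R,3R,4S)-5,7,3',4'-tetra-O-benzyl-4β-(2-ethoxyethoxy)epicatechin 3-O-(3,4,5-tri-O-benzylgallate) | CCOCCO[C@H]1c2c(OCc3ccccc3)cc(OCc3ccccc3)cc2O[C@H](c2ccc(OCc3ccccc3)c(OCc3ccccc3)c2)[C@@H]1OC(=O)c1cc(OCc2ccccc2)c(OCc2ccccc2)c(OCc2ccccc2)c1 | intermediate
6 | 2,6-dimethylbenzenethiol | Cc1cccc(C)c1S | starting material
7 | middle donor, (2R,3S,4S)-5,7,3',4'-tetra-O-benzyl-4β-(2,6-dimethylphenylthio)epicatechin 3-O-(3,4,5-tri-O-benzylgallate) (S trans to O3) | Cc1cccc(C)c1S[C@H]1c2c(OCc3ccccc3)cc(OCc3ccccc3)cc2O[C@H](c2ccc(OCc3ccccc3)c(OCc3ccccc3)c2)[C@@H]1OC(=O)c1cc(OCc2ccccc2)c(OCc2ccccc2)c(OCc2ccccc2)c1 | intermediate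
8 | (2R,3R,4S)-8-bromo-5,7,3',4'-tetra-O-benzyl-4β-(2-ethoxyethoxy)epicatechin 3-O-(3,4,5-tri-O-benzylgallate) | CCOCCO[C@H]1c2c(OCc3ccccc3)cc(OCc3ccccc3)c(Br)c2O[C@H](c2ccc(OCc3ccccc3)c(OCc3ccccc3)c2)[C@@H]1OC(=O)c1cc(OCc2ccccc2)c(OCc2ccccc2)c(OCc2ccccc2)c1 | intermediate
9 | top donor, (2R,3S,4S)-8-bromo-5,7,3',4'-tetra-O-benzyl-4β-(2,6-dimethylphenylthio)epicatechin 3-O-(3,4,5-tri-O-benzylgallate) | Cc1cccc(C)c1S[C@H]1c2c(OCc3ccccc3)cc(OCc3ccccc3)c(Br)c2O[C@H](c2ccc(OCc3ccccc3)c(OCc3ccccc3)c2)[C@@H]1OC(=O)c1cc(OCc2ccccc2)c(OCc2ccccc2)c(OCc2ccccc2)c1 | intermediate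
10 | (+)-catechin, (2R,3S) | c1c(O)cc(O)c2c1O[C@H](c1ccc(O)c(O)c1)[C@@H](O)C2 | starting material
11 | 5,7,3',4'-tetra-O-benzyl-(+)-catechin, (2R,3S) | c1c(OCc3ccccc3)cc(OCc3ccccc3)c2c1O[C@H](c1ccc(OCc3ccccc3)c(OCc3ccccc3)c1)[C@@H](O)C2 | intermediate
12 | 3,5,7,3',4'-penta-O-benzyl-(+)-catechin, (2R,3S) | c1c(OCc3ccccc3)cc(OCc3ccccc3)c2c1O[C@H](c1ccc(OCc3ccccc3)c(OCc3ccccc3)c1)[C@@H](OCc1ccccc1)C2 | intermediate
13 | top-unit C4 cation (not isolated), drawn as the cis-fused 2-(3,4,5-tribenzyloxyphenyl)-1,3-dioxolan-2-ylium triflate bridging O3 and C4 on the α face of the 8-bromo-tetra-O-benzylflavan; in equilibrium with the open benzylic cation | C1(=[O+][C@@H]2c3c(OCc4ccccc4)cc(OCc4ccccc4)c(Br)c3O[C@H](c3ccc(OCc4ccccc4)c(OCc4ccccc4)c3)[C@@H]2O1)c1cc(OCc2ccccc2)c(OCc2ccccc2)c(OCc2ccccc2)c1.[O-]S(=O)(=O)C(F)(F)F | intermediate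
14 | dimeric 4-thioether (not isolated): [8-bromo-tetra-O-benzylepicatechin 3-O-tribenzylgallate]-(4β→8)-[tetra-O-benzyl-4β-(2,6-dimethylphenylthio)epicatechin 3-O-tribenzylgallate] | Cc1cccc(C)c1S[C@H]1c2c(OCc3ccccc3)cc(OCc3ccccc3)c([C@H]3c4c(OCc5ccccc5)cc(OCc5ccccc5)c(Br)c4O[C@H](c4ccc(OCc5ccccc5)c(OCc5ccccc5)c4)[C@@H]3OC(=O)c3cc(OCc4ccccc4)c(OCc4ccccc4)c(OCc4ccccc4)c3)c2O[C@H](c2ccc(OCc3ccccc3)c(OCc3ccccc3)c2)[C@@H]1OC(=O)c1cc(OCc2ccccc2)c(OCc2ccccc2)c(OCc2ccccc2)c1 | intermediate
15 | dimer C4 cation (not isolated): the top unit of 14 attached 4β→8 to the middle unit, whose O3 and C4 are bridged on the α face as the cis-fused 2-aryl-1,3-dioxolan-2-ylium triflate | C1(=[O+][C@@H]2c3c(OCc4ccccc4)cc(OCc4ccccc4)c([C@H]4c5c(OCc6ccccc6)cc(OCc6ccccc6)c(Br)c5O[C@H](c5ccc(OCc6ccccc6)c(OCc6ccccc6)c5)[C@@H]4OC(=O)c4cc(OCc5ccccc5)c(OCc5ccccc5)c(OCc5ccccc5)c4)c3O[C@H](c3ccc(OCc4ccccc4)c(OCc4ccccc4)c3)[C@@H]2O1)c1cc(OCc2ccccc2)c(OCc2ccccc2)c(OCc2ccccc2)c1.[O-]S(=O)(=O)C(F)(F)F | intermediate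
16 | nonadeca-O-benzyl 8-bromo trimer: [8-bromo-tetra-O-benzylepicatechin 3-O-tribenzylgallate]-(4β→8)-[tetra-O-benzylepicatechin 3-O-tribenzylgallate]-(4β→8)-[penta-O-benzylcatechin] | O=C(c1cc(OCc2ccccc2)c(OCc2ccccc2)c(OCc2ccccc2)c1)O[C@@H]1[C@@H](c2c(OCc3ccccc3)cc(OCc3ccccc3)c3c2O[C@H](c2ccc(OCc4ccccc4)c(OCc4ccccc4)c2)[C@@H](OCc2ccccc2)C3)c2c(OCc3ccccc3)cc(OCc3ccccc3)c([C@H]3c4c(OCc5ccccc5)cc(OCc5ccccc5)c(Br)c4O[C@H](c4ccc(OCc5ccccc5)c(OCc5ccccc5)c4)[C@@H]3OC(=O)c3cc(OCc4ccccc4)c(OCc4ccccc4)c(OCc4ccccc4)c3)c2O[C@@H]1c1ccc(OCc2ccccc2)c(OCc2ccccc2)c1 | intermediate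
17 | epicatechin 3-O-gallate-(4β→8)-epicatechin 3-O-gallate-(4β→8)-catechin | O=C(O[C@@H]1[C@@H](c2c(O)cc(O)c3c2O[C@H](c2ccc(O)c(O)c2)[C@@H](O)C3)c2c(O)cc(O)c([C@H]3c4c(O)cc(O)cc4O[C@H](c4ccc(O)c(O)c4)[C@@H]3OC(=O)c3cc(O)c(O)c(O)c3)c2O[C@@H]1c1ccc(O)c(O)c1)c1cc(O)c(O)c(O)c1 | target

**Step count and risks**
Total: 10 steps. Longest linear sequence: 7 steps (steps 1, 2, 3, 5, 6, 9, 10).

Steps most likely to fail:

1. Step 9. The anodic oxidation may be unselective (oxidation of the alkoxyarene rings, or over-oxidation of the disulfide followed by sulfenylation of ring A). The stored cation may decay before it is captured (proton loss at C3, alkylation at a free C6). The arylthio group may also migrate between units and scramble their order. The fallback uses known hard/soft chemical activation and sets out from 8 and 7. Catalytic TMSOTf in CH2Cl2 at −78 °C ionises only the C4–O bond of 8, and C8 of 7 captures the cation to give the dimeric 4-thioether 14, now isolated. The C4–S bond of 14 is then activated with the soft thiophile N-iodosuccinimide in CH2Cl2 at −78 to −30 °C in the presence of 12. This returns to the route at 16. No compound outside the list is made (none, F0).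

2. Step 5. Regiocontrol of the bromination may be lost (attack at C6 or a second bromination), or the C4 ether may be cleaved during the reaction. The fallback sets out from 2. NBS in CH2Cl2 at −78 °C to rt should give 8-bromo-5,7,3',4'-tetra-O-benzylepicatechin F1. DDQ oxidation in the presence of 2-ethoxyethanol then gives 8-bromo-5,7,3',4'-tetra-O-benzyl-4β-(2-ethoxyethoxy)epicatechin F2. Steglich esterification of F2 with 4 (DCC, DMAP) returns to the route at 8.

3. Step 10. The hydrogenolysis may stall through catalyst poisoning by sulfur traces or precipitation of partly debenzylated material. Carbon–bromine cleavage may be slow, and the free polyphenol may degrade in the presence of HBr or amine. The fallback separates the two events and sets out from 16. Hydrodebromination with the zerovalent palladium catalyst Pd(PPh3)4 and HCO2Na in DMF at 80 °C should give the bromine-free nonadeca-O-benzyl trimer F3. Hydrogenolysis of F3 (H2, Pd(OH)2/C, THF/MeOH/H2O, no base) then returns to the route at 17.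

**Further compounds**
F0 | step 9 | none | none
F1 | step 5 | 8-bromo-5,7,3',4'-tetra-O-benzyl-(−)-epicatechin | C1c2c(OCc3ccccc3)cc(OCc3ccccc3)c(Br)c2O[C@H](c2ccc(OCc3ccccc3)c(OCc3ccccc3)c2)[C@@H]1O
F2 | step 5 | 8-bromo-5,7,3',4'-tetra-O-benzyl-4β-(2-ethoxyethoxy)epicatechin | CCOCCO[C@H]1c2c(OCc3ccccc3)cc(OCc3ccccc3)c(Br)c2O[C@H](c2ccc(OCc3ccccc3)c(OCc3ccccc3)c2)[C@@H]1O
F3 | step 10 | nonadeca-O-benzyl trimer without bromine: [tetra-O-benzylepicatechin 3-O-tribenzylgallate]-(4β→8)-[tetra-O-benzylepicatechin 3-O-tribenzylgallate]-(4β→8)-[penta-O-benzylcatechin] | O=C(c1cc(OCc2ccccc2)c(OCc2ccccc2)c(OCc2ccccc2)c1)O[C@@H]1[C@@H](c2c(OCc3ccccc3)cc(OCc3ccccc3)c3c2O[C@H](c2ccc(OCc4ccccc4)c(OCc4ccccc4)c2)[C@@H](OCc2ccccc2)C3)c2c(OCc3ccccc3)cc(OCc3ccccc3)c([C@H]3c4c(OCc5ccccc5)cc(OCc5ccccc5)cc4O[C@H](c4ccc(OCc5ccccc5)c(OCc5ccccc5)c4)[C@@H]3OC(=O)c3cc(OCc4ccccc4)c(OCc4ccccc4)c(OCc4ccccc4)c3)c2O[C@@H]1c1ccc(OCc2ccccc2)c(OCc2ccccc2)c1
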